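The fourteen-membered carbocycle is opened at C3=C4 (Horner–Wadsworth–Emmons closure) and cut at C8–C9 and C12–C13. Everything rests on the C12–C13 cut: the ring segment C9–C10–C11=C12(CH3) is a ring-opened 2,3-dihydrofuran. In one operation, the cuprate formed from the C13 alkyllithium and 5-lithio-2,3-dihydrofuran undergoes a 1,2-metallate shift and is methylated, which forms C12–C13 and C12–CH3, fixes the 11E alkene and frees the C9 hydroxyl for the next coupling. The precursor is the primary alkyllithium Li–C13–C14–C1(R)(side chain)–C2–C3H(OMe)2; its C1 centre comes from a rhodium-catalysed conjugate addition to a lactone.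

Key step: step 8

Remark: atom numbers refer to the target (ring C1–C14; C15 is the side-chain carbon on C1, C16 its CH2, C17–C20 the prenyl end); the reagents in the Conditions lines and the numbered starting materials are taken to be commercial.

Step 1
Reactants: 1 6-methylhept-5-en-2-one (sulcatone); 2 2,4,6-triisopropylbenzenesulfonohydrazide
Product: 3 (E)-N'-(6-methylhept-5-en-2-ylidene)-2,4,6-triisopropylbenzenesulfonohydrazide
Conditions: MeOH, HCl (cat.), rt
Reagents that add atoms: none
Why: Acid-catalysed hydrazone condensation of the methyl ketone, which leaves the trisubstituted alkene untouched and places the sulfonamide nitrogen syn to the methyl group as the next step requires.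

Step 2
Reactants: 3 (E)-N'-(6-methylhept-5-en-2-ylidene)-2,4,6-triisopropylbenzenesulfonohydrazide
Product: 6 potassium trifluoro(6-methylhepta-1,5-dien-2-yl)borate, via alkenyllithium 4 (not isolated), via lithium alkenylborate 5 (not isolated)
Conditions: n-BuLi (2.2 equiv), THF, −78 → 0 °C; B(Oi-Pr)3, −78 °C → rt; aq. KHF2, MeOH
Reagents that add atoms: triisopropyl borate, CC(C)OB(OC(C)C)OC(C)C; potassium hydrogen difluoride, [K+].F[H-]F
Why: Shapiro reaction: double deprotonation (N–H, then the methyl group syn to nitrogen) and loss of sulfinate and N2 give the 1-alken-2-yllithium regiospecifically, and borate capture followed by KHF2 converts it into a storable trifluoroborate.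

Step 3
Reactants: 6 potassium trifluoro(6-methylhepta-1,5-dien-2-yl)borate; 7 5,6-dihydro-2H-pyran-2-one
Product: 8 (R)-4-(6-methylhepta-1,5-dien-2-yl)tetrahydro-2H-pyran-2-one
Conditions: [Rh(cod)2]BF4 (3 mol %), (R)-BINAP, Et3N, toluene/H2O, 60 °C
Reagents that add atoms: none
Why: Hayashi–Miyaura rhodium-catalysed asymmetric 1,4-addition, established for alkenyltrifluoroborates and for this lactone: the alkenylrhodium–(R)-BINAP complex inserts the cis-enoate through its αre face, which sets the C4 (R) centre (the future C1), and water protonates the rhodium enolate.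

Step 4
Reactants: 8 (R)-4-(6-methylhepta-1,5-dien-2-yl)tetrahydro-2H-pyran-2-one
Product: 9 (R)-3-(2-hydroxyethyl)-N-methoxy-N,8-dimethyl-4-methylidenenon-7-enamide
Conditions: MeNHOMe·HCl, i-PrMgCl, THF, −20 → 0 °C
Reagents that add atoms: N,O-dimethylhydroxylamine hydrochloride, CNOC.Cl
Why: Weinreb amide formation by aminolysis of the lactone with the chloromagnesium amide gives a stable chelate, releases the C13 hydroxyl and thereby tells the two two-carbon arms on C1 apart without touching the stereocentre.

Step 5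
Reactants: 9 (R)-3-(2-hydroxyethyl)-N-methoxy-N,8-dimethyl-4-methylidenenon-7-enamide
Product: 10 (S)-3-(2-iodoethyl)-N-methoxy-N,8-dimethyl-4-methylidenenon-7-enamide
Conditions: I2, PPh3, imidazole, CH2Cl2, 0 °C
Reagents that add atoms: iodine, [I][I]
Why: Appel reaction: the primary alcohol is activated as an alkoxyphosphonium ion and displaced by iodide, imidazole keeping the medium neutral for the amide and the alkenes.

Step 6
Reactants: 10 (S)-3-(2-iodoethyl)-N-methoxy-N,8-dimethyl-4-methylidenenon-7-enamide
Product: 11 (S)-3-(2-iodoethyl)-8-methyl-4-methylidenenon-7-enal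
Conditions: i-Bu2AlH, THF, −78 °C
Reagents that add atoms: none
Why: Partial reduction of the Weinreb amide: the chelated tetrahedral aluminium adduct survives at −78 °C and collapses to the aldehyde only on work-up, while the primary iodide is not reduced at this temperature.

Step 7
Reactants: 11 (S)-3-(2-iodoethyl)-8-methyl-4-methylidenenon-7-enal
Product: 12 (S)-3-(2,2-dimethoxyethyl)-1-iodo-8-methyl-4-methylidenenon-7-ene
Conditions: HC(OMe)3, MeOH, PPTS, rt
Reagents that add atoms: trimethyl orthoformate, COC(OC)OC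
Why: Acid-catalysed acetalisation, driven by the orthoformate, masks C3 as the dimethyl acetal, which is inert to the organolithium and copper reagents of the next step; the mild acid spares the 1,1-disubstituted alkene and the iodide.

Step 8
Reactants: 12 (S)-3-(2,2-dimethoxyethyl)-1-iodo-8-methyl-4-methylidenenon-7-ene; 13 2,3-dihydrofuran
Product: 19 (3E,7R)-7-(2,2-dimethoxyethyl)-4,12-dimethyl-8-methylidenetrideca-3,11-dien-1-ol, via alkyllithium 14 (not isolated), via alkylcopper 15 (not isolated), via 5-lithio-2,3-dihydrofuran 16 (not isolated), via mixed lithium cuprate 17 (not isolated), via alkenylcopper alkoxide 18 (not isolated)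
Conditions: 12, t-BuLi (2.1 equiv), Et2O/pentane, −78 °C; CuBr·SMe2 (1 equiv), Me2S, −78 → −40 °C; 16 (from 13, t-BuLi, THF, −78 → 0 °C); −78 °C → rt; MeI, DMPU, 0 °C → rt
Reagents that add atoms: iodomethane, CI
Why: Lithium–iodine exchange on 12 gives alkyllithium 14, which with CuBr·SMe2 and 16 forms the mixed cuprate 17, where C12 carries both copper and the ring oxygen. On warming, the C13 alkyl group shifts from copper to C12 on the side opposite to the departing oxygen (1,2-metallate rearrangement with inversion at the alkenyl carbon), which opens the ring to the C9 alkoxide and leaves copper cis to C10 in 18. Iodomethane then alkylates the alkenylcopper with retention, so the methyl group ends cis to C10 and C13 trans to it. The closest known reaction type is this same rearrangement of cuprates of 5-lithio-2,3-dihydrofuran followed by electrophilic capture, used for E-trisubstituted homoallylic alcohols and applied here to a functionalised alkyl group. No ring is closed and no stereocentre is formed; the selectivity needed is the 11E geometry, which follows from the cis ring geometry of the dihydrofuran combined with invertive migration and retentive methylation, and the transfer of the alkyl group in preference to a second dihydrofuranyl group, which the 1:1:1 stoichiometry secures. The acetal, the C15=C16 and C19=C20 alkenes and the C1 centre are inert to the organolithium and organocopper species at these temperatures.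

Step 9
Reactants: 19 (3E,7R)-7-(2,2-dimethoxyethyl)-4,12-dimethyl-8-methylidenetrideca-3,11-dien-1-ol
Product: 20 (3E,7R)-7-(2,2-dimethoxyethyl)-1-iodo-4,12-dimethyl-8-methylidenetrideca-3,11-diene
Conditions: I2, PPh3, imidazole, CH2Cl2, 0 °C
Reagents that add atoms: iodine, [I][I]
Why: Appel reaction on the primary homoallylic alcohol under imidazole-buffered conditions that leave the acetal and the three alkenes intact.

Step 10
Reactants: 21 ethyltriphenylphosphonium iodide; 22 3-[(tert-butyldimethylsilyl)oxy]propanal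
Product: 26 (Z)-tert-butyl[(4-iodopent-3-en-1-yl)oxy]dimethylsilane, via ethylidene ylide 23 (not isolated), via iodophosphonium salt 24 (not isolated), via iodoethylidene ylide 25 (not isolated)
Conditions: n-BuLi, THF, 0 °C; I2, −78 °C; NaN(SiMe3)2, −78 → −20 °C; 22, −78 °C → rt
Reagents that add atoms: iodine, [I][I]
Why: Stork–Zhao-type olefination: the non-stabilised α-iodo ylide, made in the flask by iodination and deprotonation of the ethylidene ylide, reacts with the aldehyde under kinetic control to place iodine cis to the chain (Z).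

Step 11
Reactants: 26 (Z)-tert-butyl[(4-iodopent-3-en-1-yl)oxy]dimethylsilane
Product: 27 (Z)-4-iodopent-3-en-1-ol
Conditions: Bu4NF, THF, 0 °C
Reagents that add atoms: none
Why: Fluoride desilylation frees the primary alcohol; the vinyl iodide is inert to fluoride.

Step 12
Reactants: 20 (3E,7R)-7-(2,2-dimethoxyethyl)-1-iodo-4,12-dimethyl-8-methylidenetrideca-3,11-diene; 27 (Z)-4-iodopent-3-en-1-ol
Product: 30 (3Z,7E,11R)-11-(2,2-dimethoxyethyl)-4,8,16-trimethyl-12-methylideneheptadeca-3,7,15-trien-1-ol, via homoallyllithium 28 (not isolated), via lithium borate complex 29 (not isolated)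
Conditions: 20, t-BuLi (2.1 equiv), Et2O, −78 °C; B-methoxy-9-BBN, THF, −78 °C → rt; 27, Pd(dppf)Cl2, AsPh3, Cs2CO3, DMF/H2O, rt
Reagents that add atoms: none
Why: B-alkyl Suzuki–Miyaura coupling: lithium–iodine exchange and capture by B-methoxy-9-BBN give a borate whose primary alkyl group is transferred to the vinylpalladium species formed from 27, and reductive elimination with retention of the vinyl geometry forms C8–C9 and fixes the 7Z alkene.

Step 13
Reactants: 30 (3Z,7E,11R)-11-(2,2-dimethoxyethyl)-4,8,16-trimethyl-12-methylideneheptadeca-3,7,15-trien-1-ol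
Product: 31 (3Z,7E,11R)-11-(2,2-dimethoxyethyl)-1-iodo-4,8,16-trimethyl-12-methylideneheptadeca-3,7,15-triene
Conditions: I2, PPh3, imidazole, CH2Cl2, 0 °C
Reagents that add atoms: iodine, [I][I]
Why: Appel reaction on the primary homoallylic alcohol, again buffered by imidazole so that the acetal and the alkenes are preserved.

Step 14
Reactants: 31 (3Z,7E,11R)-11-(2,2-dimethoxyethyl)-1-iodo-4,8,16-trimethyl-12-methylideneheptadeca-3,7,15-triene; 32 trimethyl phosphonoacetate
Product: 34 methyl (5Z,9E,13R)-2-(dimethoxyphosphoryl)-13-(2,2-dimethoxyethyl)-6,10,18-trimethyl-14-methylidenenonadeca-5,9,17-trienoate (both C2 epimers), via sodium phosphonoacetate 33 (not isolated)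
Conditions: 32 (3 equiv), NaH, DMF, 0 °C; 31, 50 °C
Reagents that add atoms: none
Why: SN2 C-alkylation of the stabilised phosphonoacetate anion by the primary iodide (malonate-type alkylation), excess 32 suppressing dialkylation; the new centre at C4 is formed as both epimers, which is immaterial because it becomes sp2 in step 16.

Step 15
Reactants: 34 methyl (5Z,9E,13R)-2-(dimethoxyphosphoryl)-13-(2,2-dimethoxyethyl)-6,10,18-trimethyl-14-methylidenenonadeca-5,9,17-trienoate
Product: 35 methyl (5Z,9E,13R)-2-(dimethoxyphosphoryl)-6,10,18-trimethyl-14-methylidene-13-(2-oxoethyl)nonadeca-5,9,17-trienoate (both C2 epimers)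
Conditions: PPTS, acetone/H2O, 50 °C
Reagents that add atoms: water, O
Why: Mild acid-catalysed acetal hydrolysis (transacetalisation to acetone) unveils the C3 aldehyde; C1 is β to the carbonyl and cannot epimerise, and the alkenes and the phosphonoacetate tolerate pyridinium acid.

Step 16
Reactants: 35 methyl (5Z,9E,13R)-2-(dimethoxyphosphoryl)-6,10,18-trimethyl-14-methylidene-13-(2-oxoethyl)nonadeca-5,9,17-trienoate
Product: 36 methyl (1E,4R,7E,11Z)-7,11-dimethyl-4-(6-methylhepta-1,5-dien-2-yl)cyclotetradeca-1,7,11-triene-1-carboxylate (CNP0163659.1)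
Conditions: LiCl, DBU, MeCN, rt, slow addition (final ca. 1 mM)
Reagents that add atoms: none
Why: Intramolecular Horner–Wadsworth–Emmons olefination under Masamune–Roush conditions at high dilution closes the fourteen-membered ring at C3=C4, and the α-substituted phosphonoacetate delivers the favoured (E)-enoate with the ester trans to C2, as in the target.

Compound list
1 | 6-methylhept-5-en-2-one (sulcatone) | CC(=O)CCC=C(C)C | starting material
2 | 2,4,6-triisopropylbenzenesulfonohydrazide | CC(C)c1cc(C(C)C)c(S(=O)(=O)NN)c(C(C)C)c1 | starting material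
3 | (E)-N'-(6-methylhept-5-en-2-ylidene)-2,4,6-triisopropylbenzenesulfonohydrazide | C/C(CCC=C(C)C)=N\NS(=O)(=O)c1c(C(C)C)cc(C(C)C)cc1C(C)C | intermediate
4 | 6-methylhepta-1,5-dien-2-yllithium | [Li]C(=C)CCC=C(C)C | intermediate (not isolated)
5 | lithium triisopropoxy(6-methylhepta-1,5-dien-2-yl)borate | [Li+].C=C(CCC=C(C)C)[B-](OC(C)C)(OC(C)C)OC(C)C | intermediate (not isolated)
6 | potassium trifluoro(6-methylhepta-1,5-dien-2-yl)borate | [K+].C=C(CCC=C(C)C)[B-](F)(F)F | intermediate
7 | 5,6-dihydro-2H-pyran-2-one | O=C1C=CCCO1 | starting material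
8 | (R)-4-(6-methylhepta-1,5-dien-2-yl)tetrahydro-2H-pyran-2-one | O=C1C[C@@H](CCO1)C(=C)CCC=C(C)C | intermediate
9 | (R)-3-(2-hydroxyethyl)-N-methoxy-N,8-dimethyl-4-methylidenenon-7-enamide | CON(C)C(=O)C[C@@H](CCO)C(=C)CCC=C(C)C | intermediate
10 | (S)-3-(2-iodoethyl)-N-methoxy-N,8-dimethyl-4-methylidenenon-7-enamide | CON(C)C(=O)C[C@@H](CCI)C(=C)CCC=C(C)C | intermediate
11 | (S)-3-(2-iodoethyl)-8-methyl-4-methylidenenon-7-enal | O=CC[C@@H](CCI)C(=C)CCC=C(C)C | intermediate
12 | (S)-3-(2,2-dimethoxyethyl)-1-iodo-8-methyl-4-methylidenenon-7-ene | ICC[C@H](CC(OC)OC)C(=C)CCC=C(C)C | intermediate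
13 | 2,3-dihydrofuran | C1=COCC1 | starting material
14 | [(R)-3-(2,2-dimethoxyethyl)-8-methyl-4-methylidenenon-7-en-1-yl]lithium (the C13 alkyllithium) | [Li]CC[C@H](CC(OC)OC)C(=C)CCC=C(C)C | intermediate (not isolated)
15 | [(S)-3-(2,2-dimethoxyethyl)-8-methyl-4-methylidenenon-7-en-1-yl]copper | [Cu]CC[C@H](CC(OC)OC)C(=C)CCC=C(C)C | intermediate (not isolated)
16 | 5-lithio-2,3-dihydrofuran | [Li]C1=CCCO1 | intermediate (not isolated)
17 | lithium [(S)-3-(2,2-dimethoxyethyl)-8-methyl-4-methylidenenon-7-en-1-yl](4,5-dihydrofuran-2-yl)cuprate | [Li+].C1CC=C(O1)[Cu-]CC[C@H](CC(OC)OC)C(=C)CCC=C(C)C | intermediate (not isolated)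
18 | lithium (3Z,7R)-4-cuprio-7-(2,2-dimethoxyethyl)-12-methyl-8-methylidenetrideca-3,11-dien-1-olate (copper cis to C10) | [Li]OCC/C=C(\[Cu])CC[C@H](CC(OC)OC)C(=C)CCC=C(C)C | intermediate (not isolated)
19 | (3E,7R)-7-(2,2-dimethoxyethyl)-4,12-dimethyl-8-methylidenetrideca-3,11-dien-1-ol | OCC/C=C(\C)CC[C@H](CC(OC)OC)C(=C)CCC=C(C)C | intermediate
20 | (3E,7R)-7-(2,2-dimethoxyethyl)-1-iodo-4,12-dimethyl-8-methylidenetrideca-3,11-diene | ICC/C=C(\C)CC[C@H](CC(OC)OC)C(=C)CCC=C(C)C | intermediate
21 | ethyltriphenylphosphonium iodide | CC[P+](c1ccccc1)(c1ccccc1)c1ccccc1.[I-] | starting material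
22 | 3-[(tert-butyldimethylsilyl)oxy]propanal | O=CCCO[Si](C)(C)C(C)(C)C | starting material
23 | ethylidenetriphenylphosphorane | CC=P(c1ccccc1)(c1ccccc1)c1ccccc1 | intermediate (not isolated)
24 | (1-iodoethyl)triphenylphosphonium iodide | IC(C)[P+](c1ccccc1)(c1ccccc1)c1ccccc1.[I-] | intermediate (not isolated)
25 | (1-iodoethylidene)triphenylphosphorane | IC(C)=P(c1ccccc1)(c1ccccc1)c1ccccc1 | intermediate (not isolated)
26 | (Z)-tert-butyl[(4-iodopent-3-en-1-yl)oxy]dimethylsilane | I/C(C)=C\CCO[Si](C)(C)C(C)(C)C | intermediate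
27 | (Z)-4-iodopent-3-en-1-ol | I/C(C)=C\CCO | intermediate
28 | [(3E,7R)-7-(2,2-dimethoxyethyl)-4,12-dimethyl-8-methylidenetrideca-3,11-dien-1-yl]lithium | [Li]CC/C=C(\C)CC[C@H](CC(OC)OC)C(=C)CCC=C(C)C | intermediate (not isolated)
29 | lithium 9-[(3E,7R)-7-(2,2-dimethoxyethyl)-4,12-dimethyl-8-methylidenetrideca-3,11-dien-1-yl]-9-methoxy-9-borabicyclo[3.3.1]nonan-9-uide | [Li+].CO[B-]1(CC/C=C(\C)CC[C@H](CC(OC)OC)C(=C)CCC=C(C)C)C2CCCC1CCC2 | intermediate (not isolated)
30 | (3Z,7E,11R)-11-(2,2-dimethoxyethyl)-4,8,16-trimethyl-12-methylideneheptadeca-3,7,15-trien-1-ol | OCC/C=C(/C)CC/C=C(\C)CC[C@H](CC(OC)OC)C(=C)CCC=C(C)C | intermediate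
31 | (3Z,7E,11R)-11-(2,2-dimethoxyethyl)-1-iodo-4,8,16-trimethyl-12-methylideneheptadeca-3,7,15-triene | ICC/C=C(/C)CC/C=C(\C)CC[C@H](CC(OC)OC)C(=C)CCC=C(C)C | intermediate
32 | trimethyl phosphonoacetate | COC(=O)CP(=O)(OC)OC | starting material
33 | sodium salt of trimethyl phosphonoacetate | [Na+].COC(=O)[CH-]P(=O)(OC)OC | intermediate (not isolated)
34 | methyl (5Z,9E,13R)-2-(dimethoxyphosphoryl)-13-(2,2-dimethoxyethyl)-6,10,18-trimethyl-14-methylidenenonadeca-5,9,17-trienoate (both C2 epimers) | COC(=O)C(CC/C=C(/C)CC/C=C(\C)CC[C@H](CC(OC)OC)C(=C)CCC=C(C)C)P(=O)(OC)OC | intermediate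
35 | methyl (5Z,9E,13R)-2-(dimethoxyphosphoryl)-6,10,18-trimethyl-14-methylidene-13-(2-oxoethyl)nonadeca-5,9,17-trienoate (both C2 epimers) | COC(=O)C(CC/C=C(/C)CC/C=C(\C)CC[C@H](CC=O)C(=C)CCC=C(C)C)P(=O)(OC)OC | intermediate
36 | methyl (1E,4R,7E,11Z)-7,11-dimethyl-4-(6-methylhepta-1,5-dien-2-yl)cyclotetradeca-1,7,11-triene-1-carboxylate (CNP0163659.1) | C=C(CCC=C(C)C)[C@H]1C/C=C(/C(=O)OC)CC/C=C(/C)CC/C=C(\C)CC1 | target

Total step count: 16 (14 on the main line, 2 for vinyl iodide 27).
Longest linear sequence: 14 steps (steps 1–9 and 12–16, from sulcatone 1 to target 36).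

Steps most likely to fail

Step 8 (key step). The mixed cuprate may redistribute its ligands or decompose on warming before the alkyl group has migrated, and the alkenylcopper may be protonated before it is methylated; either process consumes the alkyllithium without forming C12–C13 or C12–CH3. The fallback sets out from iodide 12 and lithiated dihydrofuran 16 (made from 13 as in step 8) and returns to alcohol 19. Compound 16 would be alkylated with 12 in THF/DMPU to give (R)-5-[3-(2,2-dimethoxyethyl)-8-methyl-4-methylidenenon-7-en-1-yl]-2,3-dihydrofuran F1. MeMgBr with NiCl2(PPh3)2 in refluxing benzene would then replace the ring oxygen on C12 by methyl with retention (nickel-catalysed Grignard coupling of an enol ether; the methyl reagent has no β-hydrogen). This again places C13 trans to C10 and the oxygen on C9, giving 19.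

Step 16. Intermolecular olefination (oligomer formation) may compete with ring closure, and E selectivity may erode if the ring-forming transition state is strained. The fallback sets out from iodide 31 and returns at target 36. Heating 31 with methyl (triphenylphosphoranylidene)acetate (2 equiv, MeCN, reflux; the second equivalent deprotonates the first-formed phosphonium salt) should give the α-alkylated stabilised ylide, methyl (5Z,9E,13R)-13-(2,2-dimethoxyethyl)-6,10,18-trimethyl-14-methylidene-2-(triphenyl-λ5-phosphanylidene)nonadeca-5,9,17-trienoate F2. Aqueous HCl in THF would hydrolyse the acetal and protonate the ylide to [(5Z,9E,13R)-1-methoxy-6,10,18-trimethyl-14-methylidene-1-oxo-13-(2-oxoethyl)nonadeca-5,9,17-trien-2-yl]triphenylphosphonium chloride F3. Slow addition of F3 to Et3N in toluene at 80 °C under high dilution would regenerate the ylide, methyl (5Z,9E,13R)-6,10,18-trimethyl-14-methylidene-13-(2-oxoethyl)-2-(triphenyl-λ5-phosphanylidene)nonadeca-5,9,17-trienoate F4, which should close the ring by intramolecular Wittig reaction. Stabilised α-substituted ylides are E-selective and need no metal cation.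

Step 3. Transmetalation and insertion of the α-branched alkenyl group may be slow, so that protodeboronation and hydrolysis of the lactone compete, and facial discrimination may be incomplete. The fallback sets out from alkenyllithium 4 (made from 3 as in step 2) and returns at lactone 8, with stereocontrol by a separable oxazolidinone auxiliary.
- (S)-4-Phenyloxazolidin-2-one would be N-acylated (n-BuLi, acryloyl chloride) to (S)-3-acryloyl-4-phenyloxazolidin-2-one F5.
- Cross-metathesis with tert-butyl(but-3-en-1-yloxy)dimethylsilane (second-generation Hoveyda–Grubbs catalyst, CH2Cl2, 40 °C) should give (S)-3-[(E)-5-[(tert-butyldimethylsilyl)oxy]pent-2-enoyl]-4-phenyloxazolidin-2-one F6.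
- Compound 4 would be transmetalated (MgBr2·OEt2, CuBr·SMe2, THF/Me2S) to (6-methylhepta-1,5-dien-2-yl)copper F7.
- F7 should add to the magnesium-chelated imide on the face away from the phenyl group, giving (S)-3-[(R)-3-{2-[(tert-butyldimethylsilyl)oxy]ethyl}-8-methyl-4-methylidenenon-7-enoyl]-4-phenyloxazolidin-2-one F8; minor diastereomers are removed by chromatography.
- Bu4NF would remove the silyl group, and (S)-3-[(R)-3-(2-hydroxyethyl)-8-methyl-4-methylidenenon-7-enoyl]-4-phenyloxazolidin-2-one F9 should lactonise in the same flask to 8 with release of the auxiliary.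

Further compounds
F1 | step 8 | (R)-5-[3-(2,2-dimethoxyethyl)-8-methyl-4-methylidenenon-7-en-1-yl]-2,3-dihydrofuran | O1CCC=C1CC[C@H](CC(OC)OC)C(=C)CCC=C(C)C
F2 | step 16 | methyl (5Z,9E,13R)-13-(2,2-dimethoxyethyl)-6,10,18-trimethyl-14-methylidene-2-(triphenyl-λ5-phosphanylidene)nonadeca-5,9,17-trienoate | COC(=O)C(CC/C=C(/C)CC/C=C(\C)CC[C@H](CC(OC)OC)C(=C)CCC=C(C)C)=P(c1ccccc1)(c1ccccc1)c1ccccc1
F3 | step 16 | [(5Z,9E,13R)-1-methoxy-6,10,18-trimethyl-14-methylidene-1-oxo-13-(2-oxoethyl)nonadeca-5,9,17-trien-2-yl]triphenylphosphonium chloride | [Cl-].COC(=O)C(CC/C=C(/C)CC/C=C(\C)CC[C@H](CC=O)C(=C)CCC=C(C)C)[P+](c1ccccc1)(c1ccccc1)c1ccccc1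
F4 | step 16 | methyl (5Z,9E,13R)-6,10,18-trimethyl-14-methylidene-13-(2-oxoethyl)-2-(triphenyl-λ5-phosphanylidene)nonadeca-5,9,17-trienoate | COC(=O)C(CC/C=C(/C)CC/C=C(\C)CC[C@H](CC=O)C(=C)CCC=C(C)C)=P(c1ccccc1)(c1ccccc1)c1ccccc1
F5 | step 3 | (S)-3-acryloyl-4-phenyloxazolidin-2-one | C=CC(=O)N1[C@@H](c2ccccc2)COC1=O
F6 | step 3 | (S)-3-[(E)-5-[(tert-butyldimethylsilyl)oxy]pent-2-enoyl]-4-phenyloxazolidin-2-one | CC(C)(C)[Si](C)(C)OCC/C=C/C(=O)N1[C@@H](c2ccccc2)COC1=O
F7 | step 3 | (6-methylhepta-1,5-dien-2-yl)copper | [Cu]C(=C)CCC=C(C)C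
F8 | step 3 | (S)-3-[(R)-3-{2-[(tert-butyldimethylsilyl)oxy]ethyl}-8-methyl-4-methylidenenon-7-enoyl]-4-phenyloxazolidin-2-one | CC(C)(C)[Si](C)(C)OCC[C@H](CC(=O)N1[C@@H](c2ccccc2)COC1=O)C(=C)CCC=C(C)C
F9 | step 3 | (S)-3-[(R)-3-(2-hydroxyethyl)-8-methyl-4-methylidenenon-7-enoyl]-4-phenyloxazolidin-2-one | OCC[C@H](CC(=O)N1[C@@H](c2ccccc2)COC1=O)C(=C)CCC=C(C)C
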